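Slowness is what I look for first: in the earlier runs product stands at 2.5% and 2.6% after 1.50 min, while [substrate] is already down to 51.0% and 50.1%, so the material must wait somewhere between the two.

| setting | south-west | north-east | flask |
|---|---|---|---|
| substrate | 0.067 M | 0.15 M | 0.10 M |
| remark | run made earlier | run made earlier |  |
| time |  |  | 8.0 min |

| run | time / min | product / % | substrate / % |
|---|---|---|---|
| south-west | 0.500 | 0.1 | 78.9 |
| south-west | 1.50 | 2.5 | 51.0 |
| south-west | 3.00 | 8.0 | 24.7 |
| south-west | 5.00 | 16.2 | 10.0 |
| south-west | 6.00 | 20.6 | 7.4 |
| north-east | 0.500 | 0.3 | 79.7 |
| north-east | 1.50 | 2.6 | 50.1 |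
| north-east | 3.00 | 8.7 | 25.2 |
| north-east | 5.00 | 15.9 | 9.5 |
| north-east | 6.00 | 20.0 | 6.5 |

(standard deviation of a reading: 0.5 percentage points)

* amount of product in percent of the substrate charged, at 50 s, 3.0 min and 8.0 min

- what was read earlier has a scatter of 0.5 percentage points, one standard deviation
- steps under discussion: substrate -> intermediate A; substrate -> intermediate B; intermediate A -> product; intermediate B -> product

I need two times. The first is the fall time of substrate, read from the south-west run; the north-east run overlays it in percent although its charge differs, so I use it for the flask at 0.10 M too:

τ = 2.18 min

I take that also as the induction period of product. The second is the hold-up time, the time in which material waiting in the intermediates would turn into product at the rate of the climb, read from the mean of the two product readings at 6.00 min: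

T = (time − τ × fraction of substrate gone) / product = 19.5 min

T is longer than τ, by a factor of 8.94, so I let product climb steadily once the lag is past, and for the flask I reckon:

50 s: 0.722%
3.0 min: 7.03%
8.0 min: 30.1%

The forecast, holding that “one effective slow step suffices”, gives 0.9%, 8.2% and 29%, which differs from my figures.

The flask gives 0.844%, 7.70% and 28.3%.

    substrate → intermediate A (k = 0.0730 min⁻¹)
    substrate → intermediate B (k = 0.390 min⁻¹)
    intermediate A → product (k = 0.140 min⁻¹)
    intermediate B → product (k = 0.0460 min⁻¹)

At 8.00 min the flask still holds 62.4% as intermediate B. Carrying T to 80.0 min, where a steady climb would give more than the whole charge, I let the remainder decay instead and reckon the share not yet product as exp(−(time − τ)/T) = 1.85%; the flask then holds 97.6% product and 2.36% intermediate B.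

The data were generated by integration with made-up constants, and the scatter is random.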